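**Plan**

- Retrosynthesis: the silyl ether on O6 is cut first, then C4–C4a (intramolecular B-alkyl Suzuki coupling), then O1–C2 (palladium-catalysed asymmetric allylic etherification). This leads back to solanesyl methyl carbonate and a bromophenol made from 2,3-dimethylhydroquinone.
- Enabling feature: C2 is a tertiary ether carbon bearing the C2 methyl, C3 and the side chain. It is therefore the substituted terminus of the allyl system of solanesol, which supplies C4, C3, C2, the C2 methyl and all eight chain isoprene units in one piece. The benzene ring comes from the hydroquinone, and the dihydropyran ring is the only ring to be built.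
- Forward: the chain is joined to the arene through O1–C2 with no ring formed. The dihydropyran ring then closes at C4–C4a, and desilylation ends the route.
- Stereochemistry: C2 (R) is set by the chiral ligand in the palladium step and is not touched afterwards. The seven E-configured chain alkenes are those of all-E solanesol.

Key step: step 4

Assumption: with the all-E carbonate the (R,R)-configured ligand is taken to give the (R)-ether; the sense of induction of this ligand family depends on alkene geometry, so the first sample is correlated after ring closure and the (S,S)-ligand is used instead, with nothing else changed, if the sense is opposite.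

**Route**

Step 1
Reactants: 1 solanesol; 2 methyl chloroformate
Product: 3 solanesyl methyl carbonate
Conditions: ClCO2Me (1.5 equiv), pyridine (3 equiv), CH2Cl2, 0 °C
Reagents that add atoms: methyl chloroformate (2), COC(=O)Cl
Why: O-acylation of the primary allylic alcohol by the chloroformate with pyridine as acid scavenger should proceed without touching the nine alkenes and gives the ionisable leaving group for step 4.

Step 2
Reactants: 4 2,3-dimethylhydroquinone; 5 chlorotriisopropylsilane
Product: 6 2,3-dimethyl-4-(triisopropylsilyloxy)phenol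
Conditions: TIPSCl (1.0 equiv), 4 (2 equiv), imidazole (2.2 equiv), DMF, 0 °C to rt, argon
Reagents that add atoms: chlorotriisopropylsilane (5), CC(C)[Si](Cl)(C(C)C)C(C)C
Why: Imidazole-mediated O-silylation of a phenol; the two hydroxyls of 4 are equivalent, so only one mono-ether can form, and the excess of diol (recoverable) holds back the bis-ether.

Step 3
Reactants: 6 2,3-dimethyl-4-(triisopropylsilyloxy)phenol; 7 N-bromosuccinimide
Product: 8 2-bromo-5,6-dimethyl-4-(triisopropylsilyloxy)phenol
Conditions: NBS (1.0 equiv), i-Pr2NH (10 mol %), CH2Cl2, −40 to 0 °C, dark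
Reagents that add atoms: N-bromosuccinimide (7), O=C1CCC(=O)N1Br
Why: Amine-mediated electrophilic ortho-bromination of a phenol; the para position is blocked, and the free hydroxyl is a stronger director than the bulky silyl ether, so bromine should enter the only open position next to OH.

Step 4
Reactants: 3 solanesyl methyl carbonate; 8 2-bromo-5,6-dimethyl-4-(triisopropylsilyloxy)phenol
Product: 9 (R)-branched tertiary aryl allyl ether
Conditions: Pd2(dba)3·CHCl3 (2.5 mol %), N,N'-[(1R,2R)-cyclohexane-1,2-diyl]bis[2-(diphenylphosphanyl)benzamide] (7.5 mol %), 8 (1.2 equiv), CH2Cl2 (0.1 M), 0 °C, stopped when 3 is consumed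
Reagents that add atoms: none
Why: The zerovalent palladium–diphosphine complex ionises the carbonate of 3 with inversion to a cationic π-allyl complex whose substituted terminus carries the methyl group and the C40 chain, and the methyl carbonate anion loses CO2 to give methoxide, which deprotonates phenol 8. The aryloxide then attacks the allyl ligand on the face away from palladium at the more substituted terminus, which carries most of the positive charge in the unsymmetrical complex, so the O1–C2 bond forms as a tertiary ether; the closest known reaction is the Tsuji–Trost asymmetric allylic O-alkylation of phenols with geranyl methyl carbonate. No ring is closed in this step. The C2 stereocentre is controlled by the chiral pocket of the ligand, which distinguishes the two faces of the E-configured allyl unit; the two diastereomeric complexes interconvert by η3–η1–η3 slippage through the CH2 terminus, and the one attacked faster fixes the (R) configuration. The step needs branched-over-linear regioselectivity, secured by the single E geometry of solanesol, the ligand, and the low temperature that keeps the kinetic tertiary ether from re-ionising; it also needs chemoselectivity, secured because only the carbonate can ionise while the bromide on the electron-rich ring and the eight isolated alkenes are inert to the catalyst at 0 °C.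

Step 5
Reactants: 9 (R)-branched tertiary aryl allyl ether; 10 9-borabicyclo[3.3.1]nonane
Product: 12 O-TIPS-plastochromanol-8, via alkylborane 11 (not isolated)
Conditions: 9-BBN (1.2 equiv, 0.5 M in THF), THF, 0 °C to rt; then degassed aq K3PO4 (3 equiv), Pd(OAc)2 (5 mol %), SPhos (10 mol %), THF (0.02 M), 60 °C
Reagents that add atoms: none
Why: 9-BBN hydroborates the monosubstituted vinyl group anti-Markovnikov far faster than any of the eight trisubstituted alkenes, and the primary alkylborane, activated as its hydroxyborate, should undergo intramolecular B-alkyl Suzuki–Miyaura coupling with the aryl bromide through a seven-membered palladacycle whose reductive elimination closes the six-membered dihydropyran ring at C4–C4a, leaving the quaternary C2 stereocentre, the aryl silyl ether and the chain alkenes untouched.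

Step 6
Reactants: 12 O-TIPS-plastochromanol-8
Product: 13 plastochromanol-8
Conditions: TBAF (1.5 equiv), AcOH (1.5 equiv), THF, 0 °C to rt, argon
Reagents that add atoms: none
Why: Fluoride attacks silicon and releases the phenol (desilylation), the acetic acid buffer keeps the air-sensitive chromanol protonated, and neither the chroman ether, the C2 stereocentre nor the polyene should be affected.

**Compound list**

1 | solanesol, (2E,6E,10E,14E,18E,22E,26E,30E)-3,7,11,15,19,23,27,31,35-nonamethylhexatriaconta-2,6,10,14,18,22,26,30,34-nonaen-1-ol | CC(C)=CCC/C(C)=C/CC/C(C)=C/CC/C(C)=C/CC/C(C)=C/CC/C(C)=C/CC/C(C)=C/CC/C(C)=C/CC/C(C)=C/CO | starting material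
2 | methyl chloroformate | COC(=O)Cl | starting material
3 | solanesyl methyl carbonate (all-E methyl carbonate of 1) | CC(C)=CCC/C(C)=C/CC/C(C)=C/CC/C(C)=C/CC/C(C)=C/CC/C(C)=C/CC/C(C)=C/CC/C(C)=C/CC/C(C)=C/COC(=O)OC | intermediate
4 | 2,3-dimethylhydroquinone (2,3-dimethylbenzene-1,4-diol) | Cc1c(C)c(O)ccc1O | starting material
5 | chlorotriisopropylsilane (TIPSCl) | CC(C)[Si](Cl)(C(C)C)C(C)C | starting material
6 | 2,3-dimethyl-4-(triisopropylsilyloxy)phenol | Cc1c(C)c(O[Si](C(C)C)(C(C)C)C(C)C)ccc1O | intermediate
7 | N-bromosuccinimide | O=C1CCC(=O)N1Br | starting material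
8 | 2-bromo-5,6-dimethyl-4-(triisopropylsilyloxy)phenol | Cc1c(C)c(O[Si](C(C)C)(C(C)C)C(C)C)cc(Br)c1O | intermediate
9 | (R)-branched tertiary aryl allyl ether: 2-bromo-5,6-dimethyl-4-(triisopropylsilyloxy)phenyl ether on O3 of (3R,6E,10E,14E,18E,22E,26E,30E)-3,7,11,15,19,23,27,31,35-nonamethylhexatriaconta-1,6,10,14,18,22,26,30,34-nonaen-3-ol; the ether carbon bears methyl, vinyl and the all-E chain | CC(C)=CCC/C(C)=C/CC/C(C)=C/CC/C(C)=C/CC/C(C)=C/CC/C(C)=C/CC/C(C)=C/CC/C(C)=C/CC[C@](C)(C=C)Oc1c(Br)cc(O[Si](C(C)C)(C(C)C)C(C)C)c(C)c1C | intermediate
10 | 9-borabicyclo[3.3.1]nonane (9-BBN, sold as the dimer) | B1C2CCCC1CCC2 | starting material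
11 | alkylborane: B-alkyl-9-BBN adduct of 9 with boron on the former vinyl terminus (future C4); ether carbon spatially unchanged, formally S through the change of CIP priorities | CC(C)=CCC/C(C)=C/CC/C(C)=C/CC/C(C)=C/CC/C(C)=C/CC/C(C)=C/CC/C(C)=C/CC/C(C)=C/CC[C@](C)(CCB1C2CCCC1CCC2)Oc1c(Br)cc(O[Si](C(C)C)(C(C)C)C(C)C)c(C)c1C | intermediate
12 | O-TIPS-plastochromanol-8: (2R)-2,7,8-trimethyl-2-[(3E,7E,11E,15E,19E,23E,27E)-4,8,12,16,20,24,28,32-octamethyltritriaconta-3,7,11,15,19,23,27,31-octaenyl]-6-(triisopropylsilyloxy)chroman | CC(C)=CCC/C(C)=C/CC/C(C)=C/CC/C(C)=C/CC/C(C)=C/CC/C(C)=C/CC/C(C)=C/CC/C(C)=C/CC[C@]1(C)CCc2cc(O[Si](C(C)C)(C(C)C)C(C)C)c(C)c(C)c2O1 | intermediate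
13 | plastochromanol-8: (2R)-2,7,8-trimethyl-2-[(3E,7E,11E,15E,19E,23E,27E)-4,8,12,16,20,24,28,32-octamethyltritriaconta-3,7,11,15,19,23,27,31-octaenyl]chroman-6-ol | CC(C)=CCC/C(C)=C/CC/C(C)=C/CC/C(C)=C/CC/C(C)=C/CC/C(C)=C/CC/C(C)=C/CC/C(C)=C/CC[C@]1(C)CCc2cc(O)c(C)c(C)c2O1 | target

**Step count and risks**

Total: 6 steps. Longest linear sequence: 5 steps (steps 2, 3, 4, 5, 6 from 2,3-dimethylhydroquinone); the solanesol branch has 4 steps (1, 4, 5, 6).

Step 4. What may go wrong: the di-ortho-substituted aryloxide may be captured at the unsubstituted allyl terminus, the ligand may discriminate poorly between the two faces of the E-configured allyl unit, or the tertiary ether may re-ionise and drift to the linear isomer.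
- The fallback sets out from solanesol 1 and comes back at 9. It takes the stereocentre from a reagent-controlled epoxidation and transfers it stereospecifically.
- Sharpless asymmetric epoxidation (Ti(OiPr)4, D-(−)-diethyl tartrate, t-BuOOH, 4 Å sieves, CH2Cl2, −20 °C) reacts only at the allylic alcohol alkene and should give (2R,3R)-2,3-epoxysolanesol F1.
- I2, PPh3 and imidazole convert the primary hydroxyl into the epoxy iodide F2.
- Zinc dust in ethanol opens F2 reductively to the (R)-tertiary allylic alcohol F3; the C–O bond at the stereocentre is never broken.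
- n-BuLi followed by methyl chloroformate 2 (THF, −78 to 0 °C) gives the tertiary methyl carbonate F4.
- F4 is then substituted by the lithium aryloxide of 8 (LiN(SiMe3)2, THF) under RhCl(PPh3)3 modified with P(OMe)3, 0 °C to rt. This stereospecific rhodium-catalysed allylic etherification proceeds with net retention at the substituted terminus, because the rhodium allyl intermediate does not equilibrate its faces, and should return 9.
- The reaction type is established for hindered ortho-disubstituted aryloxides with secondary carbonates, and for tertiary carbonates with other nucleophiles; the combination used here is an extension of both.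

Step 5. What may go wrong: β-hydride elimination or protodeboronation may outrun ring-closing reductive elimination, or oxidative addition into the electron-rich bromide may be sluggish.
- The fallback sets out from 9, passes through alkylborane 11 made as in step 5, and comes back at 12. It replaces the cross-coupling by an anionic ring closure.
- Oxidation of 11 (NaOH, H2O2, THF, 0 °C) gives the primary alcohol F5.
- CBr4 and PPh3 (CH2Cl2, 0 °C) give the primary bromide F6.
- n-BuLi in THF at −100 °C exchanges the aryl bromine faster than the alkyl bromine; on warming, the aryllithium displaces the primary bromide intramolecularly (Parham cyclisation, 6-exo-tet) to close C4–C4a and give 12.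

Step 3. What may go wrong: the electron-rich silyloxyphenol may be oxidised to the quinone with loss of the silyl group, or bromine may enter next to the silyl ether.
- The fallback sets out from 4 and comes back at 8. It introduces bromine before the two oxygens are differentiated.
- Oxidation of 4 with Ag2O (Et2O, MgSO4) gives 2,3-dimethyl-1,4-benzoquinone F7.
- Conjugate addition of HBr (48 % aq HBr, CHCl3, 0 °C to rt) gives 5-bromo-2,3-dimethylbenzene-1,4-diol F8.
- TIPSCl and imidazole in DMF should silylate the less hindered hydroxyl (flanked by methyl and hydrogen rather than by methyl and bromine), which gives 8.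

**Further compounds**

F1 | step 4 | (2R,3R)-2,3-epoxysolanesol | CC(C)=CCC/C(C)=C/CC/C(C)=C/CC/C(C)=C/CC/C(C)=C/CC/C(C)=C/CC/C(C)=C/CC/C(C)=C/CC[C@@]1(C)O[C@@H]1CO
F2 | step 4 | epoxy iodide, (2S,3R)-2,3-epoxy-1-iodo derivative of F1 (same spatial arrangement as F1) | CC(C)=CCC/C(C)=C/CC/C(C)=C/CC/C(C)=C/CC/C(C)=C/CC/C(C)=C/CC/C(C)=C/CC/C(C)=C/CC[C@@]1(C)O[C@@H]1CI
F3 | step 4 | (R)-tertiary allylic alcohol, (3R,6E,10E,14E,18E,22E,26E,30E)-3,7,11,15,19,23,27,31,35-nonamethylhexatriaconta-1,6,10,14,18,22,26,30,34-nonaen-3-ol | CC(C)=CCC/C(C)=C/CC/C(C)=C/CC/C(C)=C/CC/C(C)=C/CC/C(C)=C/CC/C(C)=C/CC/C(C)=C/CC[C@](C)(C=C)O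
F4 | step 4 | tertiary methyl carbonate of F3, (R) | CC(C)=CCC/C(C)=C/CC/C(C)=C/CC/C(C)=C/CC/C(C)=C/CC/C(C)=C/CC/C(C)=C/CC/C(C)=C/CC[C@](C)(C=C)OC(=O)OC
F5 | step 5 | primary alcohol, (R)-configured 2-hydroxyethyl analogue of 9 (vinyl replaced by CH2CH2OH) | CC(C)=CCC/C(C)=C/CC/C(C)=C/CC/C(C)=C/CC/C(C)=C/CC/C(C)=C/CC/C(C)=C/CC/C(C)=C/CC[C@](C)(CCO)Oc1c(Br)cc(O[Si](C(C)C)(C(C)C)C(C)C)c(C)c1C
F6 | step 5 | primary bromide, (R)-configured 2-bromoethyl analogue of 9 | CC(C)=CCC/C(C)=C/CC/C(C)=C/CC/C(C)=C/CC/C(C)=C/CC/C(C)=C/CC/C(C)=C/CC/C(C)=C/CC[C@](C)(CCBr)Oc1c(Br)cc(O[Si](C(C)C)(C(C)C)C(C)C)c(C)c1C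
F7 | step 3 | 2,3-dimethyl-1,4-benzoquinone | CC1=C(C)C(=O)C=CC1=O
F8 | step 3 | 5-bromo-2,3-dimethylbenzene-1,4-diol | Cc1c(C)c(O)c(Br)cc1O
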